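**Retrosynthetic overview**

1. β-HIVS 19 ⇒ shikonin 17 + 3-hydroxy-3-methylbutanoic acid 18 (ester C–O bond; the side-chain OH is the only unchelated hydroxyl).
2. 17 ⇒ (deprotection) quinone 16 ⇒ Fischer carbene 14 + alkyne 9 + one CO ligand: a one-pot Dötz [3+2+1] benzannulation/CAN oxidation closes the quinone ring (C1, C2, C3, C4, C4a, C8a) with the complete side chain and its stereocentre already in place.
3. Enabling feature: the para-oxygens at C1 and C4 map onto inserted CO (C1) and the carbene C–OMe (C4), C2/C3 are the alkyne carbons and C4a/C8a come from the aryl group. The benzenoid ring (C4a, C5, C6, C7, C8, C8a) carries identical oxygens at C5 and C8, so either orientation of alkyne uptake gives the same quinone.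
4. 9 ⇒ Noyori transfer hydrogenation of TMS-ynone 6 ⇒ Weinreb amide 3 (from 4-methylpent-3-enoic acid 1) + ethynyltrimethylsilane 4; 14 ⇒ hydroquinone 10 via bis-MOM ether 11, ortho-lithiation, Cr(CO)6 and Me3OBF4.
5. Ring order: benzenoid ring bought as hydroquinone; quinone ring closed last (step 8).

Key step: step 8

Remark: the naphthazarin nucleus is a fast tautomeric system, so the target is one compound whichever ring is drawn quinoid; compounds 1, 4, 10 and 18 are taken as commercial, and 15 is written with its η6-bound Cr(CO)3 unit as a dot-separated fragment (CO ligands as Cr=C=O).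

**Route**

Step 1
Reactants: 1 4-methylpent-3-enoic acid
Product: 3 N-methoxy-N,4-dimethylpent-3-enamide, via acylimidazole 2 (not isolated)
Conditions: CDI (1.1 equiv), CH2Cl2, 0 °C → rt; then MeNH(OMe)·HCl (1.2 equiv), rt
Reagents that add atoms: N,O-dimethylhydroxylamine hydrochloride, CNOC.Cl
Why: CDI-mediated amidation (Weinreb amide formation) via the acylimidazole should proceed under near-neutral conditions, so the β,γ-alkene is not drawn into conjugation.

Step 2
Reactants: 3 N-methoxy-N,4-dimethylpent-3-enamide; 4 ethynyltrimethylsilane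
Product: 6 6-methyl-1-(trimethylsilyl)hept-5-en-1-yn-3-one, via lithium (trimethylsilyl)acetylide 5 (not isolated)
Conditions: 4, n-BuLi, THF, −78 °C; then 3, −78 → −20 °C; inverse quench into cold aq. NH4Cl
Reagents that add atoms: none
Why: Weinreb ketone synthesis, in which the N-methoxy chelate holds the tetrahedral adduct until the cold quench (no over-addition) and the weakly basic acetylide at low temperature should leave the doubly activated CH2 and the alkene position alone.

Step 3
Reactants: 6 6-methyl-1-(trimethylsilyl)hept-5-en-1-yn-3-one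
Product: 7 (R)-6-methyl-1-(trimethylsilyl)hept-5-en-1-yn-3-ol
Conditions: Ru[(R,R)-TsDPEN](p-cymene) (preformed amido complex, 1 mol %), i-PrOH (0.1 M), rt
Reagents that add atoms: none
Why: Noyori asymmetric transfer hydrogenation of an alkynyl ketone, in which outer-sphere H−/H+ delivery from the (R,R)-Ru hydride with the alkynyl group as the π substituent should give the (R)-carbinol, while the base-free medium touches neither alkyne nor skipped alkene.

Step 4
Reactants: 7 (R)-6-methyl-1-(trimethylsilyl)hept-5-en-1-yn-3-ol
Product: 8 (R)-6-methylhept-5-en-1-yn-3-ol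
Conditions: K2CO3 (0.2 equiv), MeOH, 0 °C → rt; careful concentration (volatile product)
Reagents that add atoms: none
Why: Base-catalysed methanolytic protodesilylation of the C(sp)–Si bond, which does not involve the carbinol centre.

Step 5
Reactants: 8 (R)-6-methylhept-5-en-1-yn-3-ol
Product: 9 (R)-triethyl[(6-methylhept-5-en-1-yn-3-yl)oxy]silane
Conditions: TESCl, imidazole, CH2Cl2, 0 °C
Reagents that add atoms: chlorotriethylsilane, CC[Si](Cl)(CC)CC
Why: Imidazole-promoted silyl ether formation gives a propargylic silyl ether, a class known to pass through chromium carbene benzannulation, and TES is chosen because it later falls in the same mild acid step as the aryl MOM groups.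

Step 6
Reactants: 10 hydroquinone
Product: 11 1,4-bis(methoxymethoxy)benzene
Conditions: NaH (2.5 equiv), DMF, 0 °C; MOMCl (2.5 equiv), 0 °C → rt
Reagents that add atoms: chloromethyl methyl ether, COCCl
Why: Williamson-type O-alkylation of the bis-phenoxide with the α-chloro ether installs acetal ethers that direct the lithiation in step 7 and leave under mild acid in step 9.

Step 7
Reactants: 11 1,4-bis(methoxymethoxy)benzene
Product: 14 pentacarbonyl{[2,5-bis(methoxymethoxy)phenyl](methoxy)methylidene}chromium(0), via aryllithium 12 (not isolated), via lithium acyl chromate 13 (not isolated)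
Conditions: n-BuLi (1.1 equiv), THF, 0 °C → rt; Cr(CO)6 (1.0 equiv), 0 °C → rt; evaporate; Me3OBF4 (1.3 equiv), CH2Cl2, 0 °C → rt
Reagents that add atoms: chromium hexacarbonyl, O=C=[Cr](=C=O)(=C=O)(=C=O)(=C=O)=C=O; trimethyloxonium tetrafluoroborate, C[O+](C)C.F[B-](F)(F)F
Why: Fischer carbene synthesis by MOM-directed ortho-lithiation (all four ring CH are equivalent), addition of the aryllithium to a CO ligand and O-methylation of the acyl chromate with Meerwein salt, the chromate oxygen being far more nucleophilic than the acetal oxygens.

Step 8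
Reactants: 14 pentacarbonyl{[2,5-bis(methoxymethoxy)phenyl](methoxy)methylidene}chromium(0); 9 (R)-triethyl[(6-methylhept-5-en-1-yn-3-yl)oxy]silane
Product: 16 (R)-5,8-bis(methoxymethoxy)-2-[4-methyl-1-(triethylsilyloxy)pent-3-enyl]naphthalene-1,4-dione, via tricarbonylchromium naphthol complex 15 (not isolated)
Conditions: 14 (1.3 equiv), THF (0.05 M, degassed), 50 °C, 16 h; then CAN (7 equiv), MeCN/H2O, 0 °C, 15 min
Reagents that add atoms: water, O
Why: Dötz benzannulation with oxidative work-up: thermal loss of a cis-CO from 14, insertion of the terminal alkyne (carbene carbon to the CH terminus), CO insertion to a Cr(CO)3-bound aryl vinylketene and 6π-electrocyclisation onto the only free ortho carbon of the aryl ring, then tautomerisation, give naphthol complex 15; CAN then strips Cr(CO)3 and oxidises the 4-methoxy-1-naphthol ring to the quinone, water replacing the methoxy group. The closest known reaction type is the benzannulation of aryl(alkoxy)carbene chromium complexes, 2,5-dialkoxyphenyl ones included, with terminal alkynes and with chiral propargylic silyl ethers, followed by CAN oxidation to 1,4-naphthoquinones. The one ring closed is the quinone ring, by electrocyclic closure of the C1–C8a bond after the intermolecular C3–C4 and C1–C2 bonds have been made. No new stereocentre is formed: the propargylic C–O bond is not touched, so the (R) configuration from step 3 is carried through, and the planar chirality of 15 vanishes on decomplexation. The step needs chemoselectivity for the CO-inserted phenol over indene, furan or cyclobutenone products, which an aryl carbene with a terminal alkyne in THF at moderate dilution should secure, and it needs no regiocontrol, because the identical OMOM groups at the future C5 and C8 make both alkyne orientations converge on 16. The trisubstituted alkene should be spared, since cyclopropanation by the vinylcarbene would require a bicyclo[2.1.0]pentane.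

Step 9
Reactants: 16 (R)-5,8-bis(methoxymethoxy)-2-[4-methyl-1-(triethylsilyloxy)pent-3-enyl]naphthalene-1,4-dione
Product: 17 shikonin, (R)-5,8-dihydroxy-2-(1-hydroxy-4-methylpent-3-enyl)naphthalene-1,4-dione
Conditions: 1 M aq. HCl/THF (1:3), 0 °C → rt, Ar, dark
Reagents that add atoms: none
Why: Acid-catalysed acetal hydrolysis of the two aryl MOM ethers and Si–O solvolysis of the TES ether should unveil the chelated naphthazarin and the carbinol in one operation without breaking the C–O bond at the stereocentre, and any TES already lost in step 8 converges here.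

Step 10
Reactants: 17 shikonin; 18 3-hydroxy-3-methylbutanoic acid
Product: 19 β-HIVS, (R)-1-(5,8-dihydroxy-1,4-dioxo-1,4-dihydronaphthalen-2-yl)-4-methylpent-3-enyl 3-hydroxy-3-methylbutanoate
Conditions: 18 (1.5 equiv), DCC (1.5 equiv), DMAP (0.2 equiv), CH2Cl2, 0 °C → rt
Reagents that add atoms: none
Why: Steglich esterification should acylate only the side-chain secondary hydroxyl, because the two peri phenols are locked in hydrogen bonds to the quinone carbonyls and the tertiary hydroxyl of 18 is too hindered, and acyl–O bond formation leaves the stereocentre untouched.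

**Compound list**

1 | 4-methylpent-3-enoic acid | CC(C)=CCC(=O)O | starting material
2 | 1-(imidazol-1-yl)-4-methylpent-3-en-1-one | CC(C)=CCC(=O)n1ccnc1 | intermediate (not isolated)
3 | N-methoxy-N,4-dimethylpent-3-enamide | CC(C)=CCC(=O)N(C)OC | intermediate
4 | ethynyltrimethylsilane | C#C[Si](C)(C)C | starting material
5 | lithium (trimethylsilyl)acetylide | [Li]C#C[Si](C)(C)C | intermediate (not isolated)
6 | 6-methyl-1-(trimethylsilyl)hept-5-en-1-yn-3-one | CC(C)=CCC(=O)C#C[Si](C)(C)C | intermediate
7 | (R)-6-methyl-1-(trimethylsilyl)hept-5-en-1-yn-3-ol | CC(C)=CC[C@@H](O)C#C[Si](C)(C)C | intermediate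
8 | (R)-6-methylhept-5-en-1-yn-3-ol | CC(C)=CC[C@@H](O)C#C | intermediate
9 | (R)-triethyl[(6-methylhept-5-en-1-yn-3-yl)oxy]silane | CC(C)=CC[C@@H](O[Si](CC)(CC)CC)C#C | intermediate
10 | hydroquinone (benzene-1,4-diol) | Oc1ccc(O)cc1 | starting material
11 | 1,4-bis(methoxymethoxy)benzene | COCOc1ccc(OCOC)cc1 | intermediate
12 | [2,5-bis(methoxymethoxy)phenyl]lithium | [Li]c1cc(OCOC)ccc1OCOC | intermediate (not isolated)
13 | lithium pentacarbonyl[2,5-bis(methoxymethoxy)benzoyl]chromate | [Li+].[O-]C(=[Cr](=C=O)(=C=O)(=C=O)(=C=O)=C=O)c1cc(OCOC)ccc1OCOC | intermediate (not isolated)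
14 | pentacarbonyl{[2,5-bis(methoxymethoxy)phenyl](methoxy)methylidene}chromium(0) | COC(=[Cr](=C=O)(=C=O)(=C=O)(=C=O)=C=O)c1cc(OCOC)ccc1OCOC | intermediate
15 | tricarbonyl{η6-(R)-4-methoxy-5,8-bis(methoxymethoxy)-2-[4-methyl-1-(triethylsilyloxy)pent-3-enyl]naphthalen-1-ol}chromium(0), Cr on the newly formed ring | CC(C)=CC[C@@H](O[Si](CC)(CC)CC)c1cc(OC)c2c(OCOC)ccc(OCOC)c2c1O.O=C=[Cr](=C=O)=C=O | intermediate (not isolated)
16 | (R)-5,8-bis(methoxymethoxy)-2-[4-methyl-1-(triethylsilyloxy)pent-3-enyl]naphthalene-1,4-dione | CC(C)=CC[C@@H](O[Si](CC)(CC)CC)C1=CC(=O)c2c(OCOC)ccc(OCOC)c2C1=O | intermediate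
17 | shikonin, (R)-5,8-dihydroxy-2-(1-hydroxy-4-methylpent-3-enyl)naphthalene-1,4-dione | CC(C)=CC[C@@H](O)C1=CC(=O)c2c(O)ccc(O)c2C1=O | intermediate
18 | 3-hydroxy-3-methylbutanoic acid | CC(C)(O)CC(=O)O | starting material
19 | β-HIVS, (R)-1-(5,8-dihydroxy-1,4-dioxo-1,4-dihydronaphthalen-2-yl)-4-methylpent-3-enyl 3-hydroxy-3-methylbutanoate | CC(C)=CC[C@@H](OC(=O)CC(C)(C)O)C1=CC(=O)c2c(O)ccc(O)c2C1=O | target

**Step count and risks**

Total step count: 10. Longest linear sequence: 8 (steps 1–5, 8, 9, 10); the carbene branch (steps 6, 7) joins at step 8.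

Steps most likely to fail:

1. Step 8. The chelating ortho-MOM-oxy group and the branched propargylic ether may steer the vinylcarbene away from CO insertion (cyclopentannulation, cyclobutenone formation), the carbene may decompose before it takes up the hindered alkyne, or the oxidative work-up may strip acetal and silyl groups unevenly. The fallback changes the approach: the bicyclic nucleus is bought, the side chain is attached by acylation and the stereocentre is set by reagent-controlled ketone reduction. It sets out from 3 and comes back at 16. Commercial naphthazarin is reduced and protected (Na2S2O4; then NaH, MOMCl, DMF) to 1,4,5,8-tetrakis(methoxymethoxy)naphthalene F1. Ortho-lithiation (n-BuLi, THF, 0 °C; the four ring CH are equivalent) and acylation with 3 should give 4-methyl-1-[1,4,5,8-tetrakis(methoxymethoxy)naphthalen-2-yl]pent-3-en-1-one F2. Reduction with (+)-B-chlorodiisopinocampheylborane (THF, −25 °C; aryl as the large group) should give (R)-4-methyl-1-[1,4,5,8-tetrakis(methoxymethoxy)naphthalen-2-yl]pent-3-en-1-ol F3, and TESCl/imidazole its triethylsilyl ether F4. CAN (MeCN/H2O, 0 °C) then unmasks one of the two rings oxidatively and should give 16 together with its ring isomer (R)-5,8-bis(methoxymethoxy)-6-[4-methyl-1-(triethylsilyloxy)pent-3-enyl]naphthalene-1,4-dione F5. Both are carried into step 9, where they converge on 17 because the two ring forms of the naphthazarin are tautomers.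

2. Step 9. Under aqueous acid the freed carbinol next to the electron-rich ring tautomer may ionise (erosion of enantiopurity) or add to the protonated prenyl alkene (cyclisation), and slow MOM or TES cleavage may call for forcing conditions that the naphthazarin does not tolerate. The fallback changes the approach: the carbinol is never free in acid and shikonin is bypassed. It sets out from 16 and comes back at 19. Buffered HF·pyridine (THF/pyridine, 0 °C) should remove only the silyl group and give (R)-2-(1-hydroxy-4-methylpent-3-enyl)-5,8-bis(methoxymethoxy)naphthalene-1,4-dione F6. Steglich esterification with 18 (DCC, DMAP, CH2Cl2) should give (R)-1-[5,8-bis(methoxymethoxy)-1,4-dioxo-1,4-dihydronaphthalen-2-yl]-4-methylpent-3-enyl 3-hydroxy-3-methylbutanoate F7. The two aryl MOM groups are then cleaved with the ester already in place (1 M aq. HCl/THF, 0 °C) to give 19 directly.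

3. Step 3. The skipped trisubstituted alkene may migrate into conjugation through the acidic CH2 between C=O and C=C before or during reduction, isopropoxide may add to the ynone in conjugate fashion, or facial discrimination may be insufficient. The fallback changes the approach: the stereocentre comes from allylboration and the prenyl terminus from cross-metathesis, with no enolisable ketone on the way. It sets out from 4 and comes back at 7. Formylation of 4 (n-BuLi, THF, −78 °C; DMF; buffered quench) gives 3-(trimethylsilyl)prop-2-ynal F8. Brown allylation with (+)-B-allyldiisopinocampheylborane (Et2O, −78 °C; NaOH, H2O2), with the alkynyl group in the place an aryl group takes in the chair transition state, should give (R)-1-(trimethylsilyl)hex-5-en-1-yn-3-ol F9. Cross-metathesis with 2-methyl-2-butene (Grubbs second-generation catalyst, neat, 40 °C; the silyl-capped alkyne is inert) should give 7.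

**Further compounds**

F1 | step 8 | 1,4,5,8-tetrakis(methoxymethoxy)naphthalene | COCOc1ccc(OCOC)c2c(OCOC)ccc(OCOC)c12
F2 | step 8 | 4-methyl-1-[1,4,5,8-tetrakis(methoxymethoxy)naphthalen-2-yl]pent-3-en-1-one | CC(C)=CCC(=O)c1cc(OCOC)c2c(OCOC)ccc(OCOC)c2c1OCOC
F3 | step 8 | (R)-4-methyl-1-[1,4,5,8-tetrakis(methoxymethoxy)naphthalen-2-yl]pent-3-en-1-ol | CC(C)=CC[C@@H](O)c1cc(OCOC)c2c(OCOC)ccc(OCOC)c2c1OCOC
F4 | step 8 | (R)-triethyl{4-methyl-1-[1,4,5,8-tetrakis(methoxymethoxy)naphthalen-2-yl]pent-3-enyloxy}silane | CC(C)=CC[C@@H](O[Si](CC)(CC)CC)c1cc(OCOC)c2c(OCOC)ccc(OCOC)c2c1OCOC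
F5 | step 8 | (R)-5,8-bis(methoxymethoxy)-6-[4-methyl-1-(triethylsilyloxy)pent-3-enyl]naphthalene-1,4-dione | CC(C)=CC[C@@H](O[Si](CC)(CC)CC)c1cc(OCOC)c2C(=O)C=CC(=O)c2c1OCOC
F6 | step 9 | (R)-2-(1-hydroxy-4-methylpent-3-enyl)-5,8-bis(methoxymethoxy)naphthalene-1,4-dione | CC(C)=CC[C@@H](O)C1=CC(=O)c2c(OCOC)ccc(OCOC)c2C1=O
F7 | step 9 | (R)-1-[5,8-bis(methoxymethoxy)-1,4-dioxo-1,4-dihydronaphthalen-2-yl]-4-methylpent-3-enyl 3-hydroxy-3-methylbutanoate | CC(C)=CC[C@@H](OC(=O)CC(C)(C)O)C1=CC(=O)c2c(OCOC)ccc(OCOC)c2C1=O
F8 | step 3 | 3-(trimethylsilyl)prop-2-ynal | C[Si](C)(C)C#CC=O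
F9 | step 3 | (R)-1-(trimethylsilyl)hex-5-en-1-yn-3-ol | C=CC[C@@H](O)C#C[Si](C)(C)C
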